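The plan cuts the furan ring (O1, C2–C5) at C3–C4 and O1–C5. This exploits its substitution pattern: aryl at C2, side chain at C4, hydrogen at C3 and C5. O1/C2/C3 therefore derive from an aryl methyl ketone and C4/C5 from a chloromethyl ketone. One flask operation (aldol addition, oxirane closure, acid-induced cyclodehydration) joins both halves and creates the aromatic ring with connectivity-dictated 2,4-regiochemistry. The electrophile is an (R)-α-triethylsilyloxy chloromethyl ketone that already carries the prenyl chain and the carbinol stereocentre from the chiral pool. The nucleophile is bis-TIPS-protected 2,5-dihydroxyacetophenone. Orthogonal silyl groups then permit esterification with (R)-2-methylbutanoic acid and final fluoride deprotection.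

Key step: step 5

Assumption: methyl (R)-glycidate and (R)-2-methylbutanoic acid are bought enantiopure and the Grignard reagent as its THF solution; the locants O1, C2 (aryl), C3, C4 (side chain), C5 of the final furan are also used for its open-chain precursors.

Stereochemical check: both stereocentres of the target are (R). The carbinol centre is C2 of the glycidate; none of its four bonds is ever broken, and its descriptor stays (R) in every intermediate because O > C(=O) or ring carbon > CH2 > H holds throughout.

Step 1
Reactants: 1 methyl (R)-glycidate; 2 2-methylprop-1-enylmagnesium bromide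
Product: 3 methyl (R)-2-hydroxy-5-methylhex-4-enoate
Conditions: CuBr·SMe2 (10 mol %), THF, −78 °C → −40 °C; aq. NH4Cl
Reagents that add atoms: none
Why: Copper-catalysed Grignard opening of a terminal epoxide (SN2 at the unsubstituted CH2) outruns ester attack at low temperature, and because the C2–O bond is untouched the (R) centre passes unchanged into 3.

Step 2
Reactants: 3 methyl (R)-2-hydroxy-5-methylhex-4-enoate
Product: 4 methyl (R)-5-methyl-2-(triethylsilyloxy)hex-4-enoate
Conditions: TESCl, imidazole, CH2Cl2, 0 °C → rt
Reagents that add atoms: triethylsilyl chloride (TESCl), CC[Si](Cl)(CC)CC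
Why: Imidazole-promoted silylation of a secondary alcohol installs a group that tolerates organolithium reagents and mild pyridinium acid yet can later be removed beside aryl TIPS ethers.

Step 3
Reactants: 4 methyl (R)-5-methyl-2-(triethylsilyloxy)hex-4-enoate
Product: 6 (R)-1-chloro-6-methyl-3-(triethylsilyloxy)hept-5-en-2-one, via tetrahedral lithium adduct 5 (not isolated)
Conditions: ClCH2I, MeLi·LiBr, THF/Et2O, −78 °C; AcOH/THF, −78 °C
Reagents that add atoms: chloroiodomethane, ClCI
Why: In this carbenoid acylation (chloromethyllithium homologation of an ester), LiCH2Cl made by iodine–lithium exchange in the presence of 4 adds once, the α-oxygenated adduct 5 persists at −78 °C until the cold acidic quench, and the short contact with the weakly basic carbenoid leaves the α-centre (R).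

Step 4
Reactants: 7 1-(2,5-dihydroxyphenyl)ethanone
Product: 8 1-[2,5-bis(triisopropylsilyloxy)phenyl]ethanone
Conditions: TIPSCl (2.5 equiv), imidazole, DMAP (cat), DMF, rt → 50 °C
Reagents that add atoms: triisopropylsilyl chloride (TIPSCl), CC(C)[Si](Cl)(C(C)C)C(C)C
Why: Exhaustive O-silylation of both phenols (the hydrogen-bonded ortho OH needs warming) gives bulky groups that cannot shift to the neighbouring enolate oxygen in step 5, resist buffered HF·pyridine and fall to fluoride ion at the end.

Step 5
Reactants: 8 1-[2,5-bis(triisopropylsilyloxy)phenyl]ethanone; 6 (R)-1-chloro-6-methyl-3-(triethylsilyloxy)hept-5-en-2-one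
Product: 13 (R)-triethylsilyl ether of 1-{5-[2,5-bis(triisopropylsilyloxy)phenyl]furan-3-yl}-4-methylpent-3-en-1-ol, via lithium enolate 9 (not isolated), via chlorohydrin alkoxide 10 (not isolated), via epoxy ketone 11 (not isolated), via hydroxydihydrofuran 12 (not isolated)
Conditions: 8 (1.2 equiv), LiN(i-Pr)2 (LDA, 1.1 equiv), THF, −78 °C; 6 (1.0 equiv), −78 °C → rt; PPTS (2.5 equiv), 4 Å MS, rt → 45 °C
Reagents that add atoms: none
Why: LiN(i-Pr)2 deprotonates the only acidic C–H site of 8 to give enolate 9, whose CH2 carbon adds to the carbonyl of 6 (new bond C3–C4) to give alkoxide 10, and on warming 10 displaces the neighbouring chloride (3-exo-tet) to give the β,γ-epoxy ketone 11. PPTS, added in excess over the amine, enolises the aryl ketone and activates the oxirane so that the enol oxygen alkylates at the unhindered CH2 (new bond O1–C5) to give 12, which ionises at C4 to an allylic cation stabilised by O1 and loses H from C5 to become aromatic. The closest known reaction type is the Feist–Bénary furan synthesis run in its interrupted, aldol-first form, combined with the acid-induced rearrangement of β,γ-epoxy ketones to furans. The furan ring closes by five-membered O-alkylation in which the breaking C5–O bond lies outside the new ring (5-exo-tet in the strict Baldwin sense, often called 5-endo for epoxides because both oxirane carbons enter the ring), and the conceivable side paths of 11 (opening to the γ-hydroxy enone then hemiketalisation, or hydride shift to the 4-oxo aldehyde then Paal–Knorr closure) end in the same 2,4-disubstituted furan. No lasting stereocentre is made, because the C4 centre of 10 to 12 (formed as a mixture) becomes sp2, while the (R) carbinol centre sits outside the ring and keeps all four bonds. The step needs carbonyl addition to outrun both SN2 attack at CH2Cl (which would lead through a 1,4-diketone to the 2,5-isomer) and proton transfer from 6, and this should be secured by the double inductive activation of the carbonyl by α-Cl and α-OSi, by chloride as a modest SN2 leaving group, by a lithium enolate at −78 °C with no free amide base left, and by the bulky ortho-OTIPS group.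

Step 6
Reactants: 13 (R)-triethylsilyl ether of 1-{5-[2,5-bis(triisopropylsilyloxy)phenyl]furan-3-yl}-4-methylpent-3-en-1-ol
Product: 14 (R)-1-{5-[2,5-bis(triisopropylsilyloxy)phenyl]furan-3-yl}-4-methylpent-3-en-1-ol
Conditions: HF·pyridine, pyridine, THF, 0 °C
Reagents that add atoms: none
Why: In this selective desilylation with buffered acidic fluoride the small alkyl TES ether is cleaved far faster than the bulky aryl TIPS ethers, and the excess pyridine keeps the medium too mild to ionise the furylic carbinol, so (R) is kept.

Step 7
Reactants: 14 (R)-1-{5-[2,5-bis(triisopropylsilyloxy)phenyl]furan-3-yl}-4-methylpent-3-en-1-ol; 15 (R)-2-methylbutanoic acid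
Product: 16 (R)-1-{5-[2,5-bis(triisopropylsilyloxy)phenyl]furan-3-yl}-4-methylpent-3-enyl (R)-2-methylbutanoate
Conditions: DCC, DMAP (cat), CH2Cl2, 0 °C → rt
Reagents that add atoms: none
Why: Steglich esterification acylates the oxygen without touching the carbinol C–O bond and, with catalytic DMAP at low temperature, should not enolise the α-branched aliphatic acyl donor, so both (R) centres are conserved.

Step 8
Reactants: 16 (R)-1-{5-[2,5-bis(triisopropylsilyloxy)phenyl]furan-3-yl}-4-methylpent-3-enyl (R)-2-methylbutanoate
Product: 17 (R)-1-[5-(2,5-dihydroxyphenyl)furan-3-yl]-4-methylpent-3-enyl (R)-2-methylbutanoate (target)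
Conditions: TBAF/AcOH (equimolar), degassed THF, 0 °C, Ar
Reagents that add atoms: none
Why: Fluoride-induced cleavage of aryl silyl ethers is fast because phenoxide leaves silicon easily, and the acetic acid buffer under argon protonates the phenoxides at once, which shields the hindered ester from basic attack and the hydroquinone from aerial oxidation.

Compound list
1 | methyl (R)-glycidate (methyl (R)-oxirane-2-carboxylate) | COC(=O)[C@H]1CO1 | starting material
2 | 2-methylprop-1-enylmagnesium bromide | CC(C)=C[Mg]Br | starting material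
3 | methyl (R)-2-hydroxy-5-methylhex-4-enoate | COC(=O)[C@H](O)CC=C(C)C | intermediate
4 | methyl (R)-5-methyl-2-(triethylsilyloxy)hex-4-enoate | COC(=O)[C@H](O[Si](CC)(CC)CC)CC=C(C)C | intermediate
5 | lithium (3R)-1-chloro-2-methoxy-6-methyl-3-(triethylsilyloxy)hept-5-en-2-olate (C2 undefined, not isolated) | [Li+].[O-]C(CCl)(OC)[C@H](O[Si](CC)(CC)CC)CC=C(C)C | intermediate
6 | (R)-1-chloro-6-methyl-3-(triethylsilyloxy)hept-5-en-2-one | ClCC(=O)[C@H](O[Si](CC)(CC)CC)CC=C(C)C | intermediate
7 | 1-(2,5-dihydroxyphenyl)ethanone | CC(=O)c1cc(O)ccc1O | starting material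
8 | 1-[2,5-bis(triisopropylsilyloxy)phenyl]ethanone | CC(=O)c1cc(O[Si](C(C)C)(C(C)C)C(C)C)ccc1O[Si](C(C)C)(C(C)C)C(C)C | intermediate
9 | lithium 1-[2,5-bis(triisopropylsilyloxy)phenyl]ethenolate (not isolated) | [Li+].[O-]C(=C)c1cc(O[Si](C(C)C)(C(C)C)C(C)C)ccc1O[Si](C(C)C)(C(C)C)C(C)C | intermediate
10 | lithium alkoxide of (4R)-1-[2,5-bis(triisopropylsilyloxy)phenyl]-3-(chloromethyl)-3-hydroxy-7-methyl-4-(triethylsilyloxy)oct-6-en-1-one (C3 epimers, not isolated) | [Li+].[O-]C(CCl)(CC(=O)c1cc(O[Si](C(C)C)(C(C)C)C(C)C)ccc1O[Si](C(C)C)(C(C)C)C(C)C)[C@H](O[Si](CC)(CC)CC)CC=C(C)C | intermediate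
11 | 1-[2,5-bis(triisopropylsilyloxy)phenyl]-2-{2-[(R)-4-methyl-1-(triethylsilyloxy)pent-3-enyl]oxiran-2-yl}ethanone (oxirane C2 epimers, not isolated) | O=C(CC1(CO1)[C@H](O[Si](CC)(CC)CC)CC=C(C)C)c1cc(O[Si](C(C)C)(C(C)C)C(C)C)ccc1O[Si](C(C)C)(C(C)C)C(C)C | intermediate
12 | 5-[2,5-bis(triisopropylsilyloxy)phenyl]-3-[(R)-4-methyl-1-(triethylsilyloxy)pent-3-enyl]-2,3-dihydrofuran-3-ol (C3 epimers, not isolated) | OC1(COC(=C1)c2cc(O[Si](C(C)C)(C(C)C)C(C)C)ccc2O[Si](C(C)C)(C(C)C)C(C)C)[C@H](O[Si](CC)(CC)CC)CC=C(C)C | intermediate
13 | (R)-triethylsilyl ether of 1-{5-[2,5-bis(triisopropylsilyloxy)phenyl]furan-3-yl}-4-methylpent-3-en-1-ol | CC[Si](CC)(CC)O[C@H](CC=C(C)C)c1coc(-c2cc(O[Si](C(C)C)(C(C)C)C(C)C)ccc2O[Si](C(C)C)(C(C)C)C(C)C)c1 | intermediate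
14 | (R)-1-{5-[2,5-bis(triisopropylsilyloxy)phenyl]furan-3-yl}-4-methylpent-3-en-1-ol | O[C@H](CC=C(C)C)c1coc(-c2cc(O[Si](C(C)C)(C(C)C)C(C)C)ccc2O[Si](C(C)C)(C(C)C)C(C)C)c1 | intermediate
15 | (R)-2-methylbutanoic acid | CC[C@@H](C)C(=O)O | starting material
16 | (R)-1-{5-[2,5-bis(triisopropylsilyloxy)phenyl]furan-3-yl}-4-methylpent-3-enyl (R)-2-methylbutanoate | CC[C@@H](C)C(=O)O[C@H](CC=C(C)C)c1coc(-c2cc(O[Si](C(C)C)(C(C)C)C(C)C)ccc2O[Si](C(C)C)(C(C)C)C(C)C)c1 | intermediate
17 | (R)-1-[5-(2,5-dihydroxyphenyl)furan-3-yl]-4-methylpent-3-enyl (R)-2-methylbutanoate | CC[C@@H](C)C(=O)O[C@H](CC=C(C)C)c1coc(-c2cc(O)ccc2O)c1 | target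

Total step count: 8
Longest linear sequence: 7 (steps 1, 2, 3, 5, 6, 7, 8)

Steps most likely to fail

1. Step 5.
- **What may go wrong:** proton transfer from the chloroketone to the enolate, retro-aldol cleavage of the lithium aldolate while it is warmed, and competing C-alkylation at CH2Cl. Partial loss of the TES group under PPTS would be harmless, because it only anticipates step 6.
- **Fallback, from 8 (with 6) back to 11:** the basic enolate is replaced by a neutral enol silane and each event is run separately. Treatment of 8 with TMSOTf/Et3N (CH2Cl2, 0 °C) should give the trimethylsilyl enol ether F1. A Mukaiyama aldol addition of F1 to 6 (BF3·OEt2, CH2Cl2, −78 °C, aqueous work-up) should give the isolable chlorohydrin F2. DBU (CH2Cl2, 0 °C → rt) closes the oxirane to 11, and catalytic PPTS in toluene takes 11 on to 13 as in step 5.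

2. Step 3.
- **What may go wrong:** collapse of the tetrahedral adduct before the quench followed by a second carbenoid addition, or decomposition of the carbenoid faster than acylation.
- **Fallback, from 4 back to 6:** the acyl donor is changed rather than the carbenoid conditions. Transamidation of 4 with MeNH(OMe)·HCl and i-PrMgCl (THF, −20 °C) should give the Weinreb amide F3. Its chelated adduct with LiCH2Cl (ClCH2I, MeLi·LiBr, −78 °C) cannot release a ketone until the quench, and then delivers 6.

3. Step 6.
- **What may go wrong:** erosion of the aryl silyl ethers by fluoride, or acid-induced ionisation at the furylic carbinol with loss of configurational purity.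
- **Fallback, from 13 back to 14:** selectivity is moved from the deprotection to the protection event, and acidic fluoride is avoided. Global desilylation of 13 with buffered TBAF/AcOH (THF, 0 °C, Ar) should give the triol F4. Its two phenols are then re-silylated with TIPSCl (2.1 equiv) and imidazole in DMF at 0 °C. Under these conditions a hindered secondary alcohol reacts only very slowly, so 14 results.

Further compounds
F1 | step 5 | 1-[2,5-bis(triisopropylsilyloxy)phenyl]-1-(trimethylsilyloxy)ethene | C=C(O[Si](C)(C)C)c1cc(O[Si](C(C)C)(C(C)C)C(C)C)ccc1O[Si](C(C)C)(C(C)C)C(C)C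
F2 | step 5 | (4R)-1-[2,5-bis(triisopropylsilyloxy)phenyl]-3-(chloromethyl)-3-hydroxy-7-methyl-4-(triethylsilyloxy)oct-6-en-1-one (C3 epimers) | OC(CCl)(CC(=O)c1cc(O[Si](C(C)C)(C(C)C)C(C)C)ccc1O[Si](C(C)C)(C(C)C)C(C)C)[C@H](O[Si](CC)(CC)CC)CC=C(C)C
F3 | step 3 | (R)-N-methoxy-N,5-dimethyl-2-(triethylsilyloxy)hex-4-enamide | CON(C)C(=O)[C@H](O[Si](CC)(CC)CC)CC=C(C)C
F4 | step 6 | (R)-2-[4-(1-hydroxy-4-methylpent-3-enyl)furan-2-yl]benzene-1,4-diol | O[C@H](CC=C(C)C)c1coc(-c2cc(O)ccc2O)c1
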